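| flask | X | E | remark | time |
|---|---|---|---|---|
| cedar | 0.050 M | 0.050 M | run made earlier |  |
| ash | 0.050 M | 0.070 M | run made earlier |  |
| alder | 0.050 M | 0.11 M | run made earlier |  |
| oak | 0.10 M | 0.050 M | run made earlier |  |
| amber | 0.050 M | 0.0500 M | everything together at the start | 4.0 d |
| blue | 0.050 M (in portions, 3, over 3.0 d) | 0.0500 M | first portion at the start, last at 3.0 d | 4.0 d |
| ochre | 0.050 M | 0.0500 M (fed, over 3.0 d) | all else is in the flask from the start; the feed brings no volume worth counting | 4.0 d |
| teal | 0.050 M (fed, over 3.0 d) | 0.0500 M | all else is in the flask from the start; the feed brings no volume worth counting | 4.0 d |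

| run | time / d | Z / % | D / % |
|---|---|---|---|
| cedar | 0.333 | 3.0 | 28.6 |
| cedar | 1.04 | 22.6 | 31.5 |
| cedar | 1.67 | 36.9 | 25.4 |
| cedar | 3.00 | 53.7 | 18.6 |
| cedar | 4.00 | 60.4 | 14.7 |
| ash | 0.833 | 25.1 | 37.1 |
| ash | 1.67 | 48.5 | 28.6 |
| ash | 2.50 | 62.2 | 21.0 |
| ash | 3.00 | 65.9 | 18.0 |
| ash | 4.00 | 74.7 | 14.8 |
| alder | 0.333 | 9.6 | 45.4 |
| alder | 1.04 | 46.1 | 37.4 |
| alder | 1.67 | 63.1 | 26.6 |
| alder | 3.00 | 80.5 | 16.5 |
| alder | 4.00 | 85.7 | 12.6 |
| oak | 0.333 | 4.8 | 21.4 |
| oak | 1.04 | 21.0 | 18.9 |
| oak | 1.67 | 29.1 | 13.6 |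
| oak | 3.00 | 38.0 | 8.0 |
| oak | 4.00 | 40.3 | 6.2 |

(scatter of a reading: 0.5 percentage points)

- steps that have been proposed: X + E <-> D + Q; D + Q -> Z; E -> G

1. the flask with the highest amount of Z, in percent of the X charged ("all alike" if they lie within 1.5 percentage points) (amber / blue / ochre / teal / all alike)
2. final Z, as a percentage of the X charged, in amber
3. final Z, as a percentage of the X charged, in blue
4. final Z, as a percentage of the X charged, in ochre
5. final Z, as a percentage of the X charged, in teal

At early times cedar built D first: at 0.333 d, with d and z meaning D and Z as fractions of the X charged, d stood at 28.6% and z at 3.0%. So Z lags a stock, like a second stage behind a first. The proposed steps X + E <-> D + Q and D + Q -> Z make and spend D and Q in pairs, so with no Q charged the two stay equal, and the rate of z should go as d squared, second order in the intermediate. Cedar's last interval gives the drain constant κ, the daily gain of z divided by d squared: 2.45 /d, a reading. Oak, with twice the X, read 4.64 /d, so κ goes with the X charged.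

Amber is cedar's recipe, so I expected 60.4%. Reaching that by 4.00 d takes a root-mean-square d of 24.8%. But in blue, ochre and teal the dosed species is the limiting reagent at first: after 1.00 d, a third of it is in. I lent those flasks cedar's middle d, 22.0%, counted over the last 3.00 d or the whole 4.0 d: z from 35.6% to 47.4%, less than amber.

The forecast named amber, with 60.4%, and 38% in blue, 44% in ochre, 40% in teal: “Because Z is second order in D and Q, dosing hurts, so amber wins.”

The flask gave 60.7% in amber; 40.2% in blue, 45.3% in ochre and 41.6% in teal lay inside my bracket. At 4.00 d ochre held d at 21.9% against 14.7% in amber. With κ, ochre was then gaining 0.118 /d, faster than amber's 0.0529 /d.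

    X + E ⇌ D + Q (K = 1.70, k = 0.0200 /M/min)
    D + Q → Z (k = 0.0370 /M/min)
    E → G (k = 6.00 × 10⁻⁵ /min)

The neighbour, blue with 0.085 M of E, has the same X charge and so the same κ; its d of 24.9% at 4.00 d, lent to the last 3.0 d or the whole 4.0 d, gives z from 45.6% to 60.8%. The computed result is 55.1%.

The numbers in the tables are calculated for substances that don't exist; scatter was added.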